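The runs were generated by integration with made-up constants, and the scatter is random.

Friday's flask stopped with starting material unused: the reading was 47.9% at 15.0 min and 47.7% at 40.0 min. We suppose that its 20 mM of partner was spent on the 16.2 mM of starting material that went. Dividing gives 1.23, which we call the partner price: mM of partner paid per mM of starting material used, read here from one flask and carrying its scatter. We reckon a flask's bill as its starting material times this price, and where the bill exceeds the partner charged we take partner as the limiting reagent.

| flask | starting material | partner | remark | time |
|---|---|---|---|---|
| Saturday's | 12 mM | 20 mM | run made earlier |  |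
| Friday's | 31 mM | 20 mM | run made earlier |  |
| red | 10 mM | 20.0 mM |  | 40 min |
| violet | 20 mM | 20.0 mM |  | 40 min |
| green | 20 mM | 10.0 mM |  | 40 min |
| ochre | 10 mM | 10.0 mM |  | 40 min |

| run | time / min | target / % | starting material / % |
|---|---|---|---|
| Saturday's | 10.0 | 54.6 | 6.2 |
| Saturday's | 20.0 | 51.9 | 1.9 |
| Saturday's | 30.0 | 44.5 | 0 |
| Saturday's | 40.0 | 42.3 | 1.0 |
| Friday's | 3.00 | 32.0 | 54.4 |
| Friday's | 8.00 | 32.7 | 51.1 |
| Friday's | 15.0 | 30.2 | 47.9 |
| Friday's | 40.0 | 24.1 | 47.7 |

(each reading ± 1 percentage point)

- ranking by amount of target, in percent of the starting material charged, from high to low, at 40 min (red / violet / green / ochre)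
- the same order at 2.5 h (red / violet / green / ochre)
- the amount of target, in percent of the starting material charged of the flask you put first, at 40 min
- the amount of target, in percent of the starting material charged of the flask you put last, at 40 min

Saturday's bill is 14.8 mM, less than its 20 mM of partner, and its starting material did fall to 1.0%. Red's bill of 12.3 mM is also covered. Violet's 24.7 mM is not, nor is ochre's 12.3 mM, and at this price the partner of each pays for 81.1% of its starting material. Green has the least partner per starting material of the four flasks, 0.500, so here is its ledger, supposing a side path that takes two partner per starting material:

[partner] charged: 10.0 mM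
starting material bought: 8.11 mM, leaving 59.5%
side path: 1.89 mM of starting material, 3.78 mM of partner
target path: 6.21 mM of starting material, the same of partner

The books close on 10.0 mM. Friday kept 0.461 of target per starting material used at its last reading. With that share we estimate green at 18.7%, and since its 40.5% of paid-for charge is lower than violet's, we put it last.

The forecast, made from the same runs, says ochre > red > violet > green at 40 min and ochre > red > violet > green at 2.5 h, with 48% first and 25% last, holding that “everything decays by the same factor, so the order is unchanged”. Its last value stands above ours.

The flasks give ochre > red > violet > green at 40 min and ochre > red > violet > green at 2.5 h, with ochre at 43.8% and green at 21.8% at 40 min.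

    starting material + 2 partner → side product (k = 16.0 /M²/s)
    target ⇌ isomer of the product (K = 1.50, k = 3.10 × 10⁻⁴ /s)
    starting material + partner → target (k = 0.420 /M/s)

Green ends with 56% of its starting material and 0% of its partner, a price of 1.15 over the run. At its start the target step used starting material 2.6 times as fast as the side step, a momentary price of 1.28. In a neighbour, green with 6.0 mM of partner, Friday's price foretells 75.7% of the starting material left, and that flask holds 72.6%.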